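**Plan**
1. Retrosynthesis cuts the C5–C6 bond (ring-closing Suzuki coupling), the C23 ester and the C19–C20 bond (Suzuki coupling); this gives a cis-decalin core, a C20–C27 alkenyl boronate and (2E,4Z)-5-iodohexa-2,4-dienoic acid.
2. The cyclohexane ring C9–C10–C11–C12–C13–C14 is traced back to a cis-fused cyclopentanone (C9, C10, C11, C13, C14). The enabling feature is that C11 (OMe) and C13 (O) are 1,3-related across a lone CH2 (C12): a 2-(iodomethyl)-2-methoxy ketone passes C12 into the ring by a radical 1,2-acyl shift and leaves an α-methoxy radical at C11.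
3. The cyclopentane and the cyclohexene (C8, C9, C14–C17) arise together, earlier, by an intramolecular Diels–Alder reaction of a (Z)-enoate/(E,E)-dienyne (bonds C9–C14 and C8–C17).
4. Forward order: triene, cis-hydrindene, iodomethoxylation and oxidation, ring expansion, C13 reduction, vinyl iodide, side chain by Suzuki coupling, ester, 16-membered ring by Suzuki coupling, carbamate.
5. Stereochemistry: C13 (CBS reduction) steers the cycloaddition face (C8, C9, C14, C17; Z-enoate, E,E-diene, endo); C11 and C13 come from axial H-atom and hydride delivery on the cis-decalin; C22–C25 from two tartrate crotylborations on D-alaninal (C26).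

Key step: step 16

Remark: locants C1–C27 are those of superstolide A (C1 lactone carbonyl, C8 quaternary carbon, C9/C14 ring fusion, C11 methoxy carbon, C13 carbamate carbon, C23 lactone-oxygen carbon).
Assumption: methanol may enter from either face in step 13, so 16–18 are taken as C11 epimers (C11 drawn without configuration); C11 becomes a planar radical in step 16, so this has no consequence.

**Core (steps 1–20)**

Step 1
Reactants: 1 (E)-1,2-dichloroethene
Product: 2 (E)-1-chloropent-1-en-3-yne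
Conditions: propyne (1 equiv), 1 (5 equiv), Pd(PPh3)4 (5 mol %), CuI (10 mol %), n-BuNH2, Et2O, 20 °C
Reagents that add atoms: propyne, CC#C
Why: Sonogashira coupling stops at the mono-enyne when the dihalide is in excess, and oxidative addition into the C–Cl bond keeps the E geometry.

Step 2
Reactants: 2 (E)-1-chloropent-1-en-3-yne
Product: 3 trimethyl[(E)-hept-3-ene-1,5-diyn-1-yl]silane
Conditions: ethynyltrimethylsilane, PdCl2(PhCN)2 (5 mol %), CuI (10 mol %), piperidine, 20 °C
Reagents that add atoms: ethynyltrimethylsilane, C#C[Si](C)(C)C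
Why: A second Sonogashira coupling on the enyne-activated vinyl chloride adds the silyl-capped alkyne with retention of the E alkene.

Step 3
Reactants: 4 4-[(tert-butyldimethylsilyl)oxy]butanal
Product: 5 4-[(tert-butyldimethylsilyl)oxy]-2-methylidenebutanal
Conditions: aq. CH2O (37 %), pyrrolidine (10 mol %), propionic acid (10 mol %), i-PrOH, 45 °C
Reagents that add atoms: formaldehyde, C=O
Why: Amine-catalysed Mannich condensation and elimination (organocatalytic α-methylenation of an aldehyde) gives the 2-substituted acrolein.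

Step 4
Reactants: 3 trimethyl[(E)-hept-3-ene-1,5-diyn-1-yl]silane; 5 4-[(tert-butyldimethylsilyl)oxy]-2-methylidenebutanal
Product: 7 rac-(E)-1-[(tert-butyldimethylsilyl)oxy]-3-methylideneundec-7-ene-5,9-diyn-4-ol, via lithium acetylide 6 (not isolated)
Conditions: MeLi·LiBr (1.0 equiv), THF, 0 to 20 °C; then 5, −78 °C; aq. NH4Cl
Reagents that add atoms: none
Why: MeLi removes the alkynyl silyl group as Me4Si and the lithium acetylide adds 1,2 to the enal at −78 °C (acetylide addition to an aldehyde); the racemic carbinol is corrected in steps 5 and 6.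

Step 5
Reactants: 7 rac-(E)-1-[(tert-butyldimethylsilyl)oxy]-3-methylideneundec-7-ene-5,9-diyn-4-ol
Product: 8 (E)-1-[(tert-butyldimethylsilyl)oxy]-3-methylideneundec-7-ene-5,9-diyn-4-one
Conditions: MnO2 (activated, 20 equiv), CH2Cl2, 20 °C
Reagents that add atoms: none
Why: MnO2 oxidises the doubly activated (allylic and propargylic) alcohol selectively to the ynone.

Step 6
Reactants: 8 (E)-1-[(tert-butyldimethylsilyl)oxy]-3-methylideneundec-7-ene-5,9-diyn-4-one
Product: 9 (4R,7E)-1-[(tert-butyldimethylsilyl)oxy]-3-methylideneundec-7-ene-5,9-diyn-4-ol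
Conditions: (R)-2-methyl-CBS-oxazaborolidine (0.3 equiv), catecholborane (1.5 equiv), toluene, −78 °C; then MeOH, aq. NaOH
Reagents that add atoms: none
Why: Corey–Bakshi–Shibata reduction distinguishes the slim alkynyl group from the branched 2-alkenyl group, so the (R)-catalyst should give the (R)-propargylic alcohol (C13) by 1,2-reduction.

Step 7
Reactants: 9 (4R,7E)-1-[(tert-butyldimethylsilyl)oxy]-3-methylideneundec-7-ene-5,9-diyn-4-ol
Product: 10 (4S,5E,7E)-1-[(tert-butyldimethylsilyl)oxy]-3-methylideneundeca-5,7-dien-9-yn-4-ol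
Conditions: NaAlH2(OCH2CH2OMe)2 (2.5 equiv), THF, 0 °C; aq. Rochelle salt
Reagents that add atoms: none
Why: Alkoxide-directed trans-hydroalumination reduces only the propargylic alkyne to the (E)-alkene and leaves the remote, undirected alkyne untouched.

Step 8
Reactants: 10 (4S,5E,7E)-1-[(tert-butyldimethylsilyl)oxy]-3-methylideneundeca-5,7-dien-9-yn-4-ol
Product: 11 (4S,5E,7E)-1-[(tert-butyldimethylsilyl)oxy]-3-methylidene-4-[(triisopropylsilyl)oxy]undeca-5,7-dien-9-yne
Conditions: i-Pr3SiOTf, 2,6-lutidine, CH2Cl2, −78 to 0 °C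
Reagents that add atoms: triisopropylsilyl triflate, CC(C)[Si](OS(=O)(=O)C(F)(F)F)(C(C)C)C(C)C
Why: Silylation under basic, non-ionising conditions protects the bis-allylic alcohol and installs the bulky group that biases the cycloaddition.

Step 9
Reactants: 11 (4S,5E,7E)-1-[(tert-butyldimethylsilyl)oxy]-3-methylidene-4-[(triisopropylsilyl)oxy]undeca-5,7-dien-9-yne
Product: 12 (4S,5E,7E)-3-methylidene-4-[(triisopropylsilyl)oxy]undeca-5,7-dien-9-yn-1-ol
Conditions: pyridinium p-toluenesulfonate (0.2 equiv), MeOH/CH2Cl2 1:1, 0 to 20 °C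
Reagents that add atoms: none
Why: Acid-catalysed methanolysis removes the primary TBS ether far faster than the hindered secondary TIPS ether.

Step 10
Reactants: 12 (4S,5E,7E)-3-methylidene-4-[(triisopropylsilyl)oxy]undeca-5,7-dien-9-yn-1-ol
Product: 13 (4S,5E,7E)-3-methylidene-4-[(triisopropylsilyl)oxy]undeca-5,7-dien-9-ynal
Conditions: Dess–Martin periodinane, NaHCO3, CH2Cl2, 0 °C; used crude
Reagents that add atoms: none
Why: Buffered Dess–Martin oxidation is base-free, so the β,γ-unsaturated aldehyde should not isomerise into conjugation.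

Step 11
Reactants: 13 (4S,5E,7E)-3-methylidene-4-[(triisopropylsilyl)oxy]undeca-5,7-dien-9-ynal
Product: 14 ethyl (2Z,6S,7E,9E)-2-methyl-5-methylidene-6-[(triisopropylsilyl)oxy]trideca-2,7,9-trien-11-ynoate
Conditions: ethyl 2-[bis(2,2,2-trifluoroethoxy)phosphoryl]propanoate, KN(SiMe3)2, 18-crown-6, THF, −78 °C
Reagents that add atoms: ethyl 2-[bis(2,2,2-trifluoroethoxy)phosphoryl]propanoate, CCOC(=O)C(C)P(=O)(OCC(F)(F)F)OCC(F)(F)F
Why: Still–Gennari olefination gives the (Z)-trisubstituted enoate under kinetic control at −78 °C, where olefination should outrun enolisation of the aldehyde.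

Step 12
Reactants: 14 ethyl (2Z,6S,7E,9E)-2-methyl-5-methylidene-6-[(triisopropylsilyl)oxy]trideca-2,7,9-trien-11-ynoate
Product: 15 cis-hydrindene: ethyl 4-methyl-2-methylidene-5-(prop-1-yn-1-yl)-1-[(triisopropylsilyl)oxy]-2,3,3a,4,5,7a-hexahydro-1H-indene-4-carboxylate (C8, C9, C14, C17 as in the target; OTIPS cis to H14)
Conditions: toluene (0.01 M), BHT (cat.), 165 °C, sealed tube
Reagents that add atoms: none
Why: The intramolecular Diels–Alder reaction of a (Z)-dienophile nonatriene goes through the endo, cis-fused transition state (ester and tether under the diene), the E,E-diene puts C13 and C18 cis to C7 and C10, and the bulky OTIPS group on C13 should take the convex side away from the forming cyclohexene, which fixes the diene face and with it C8, C9, C14 and C17.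

Step 13
Reactants: 15 cis-hydrindene with C11 exocyclic methylene
Product: 16 ethyl 2-(iodomethyl)-2-methoxy-4-methyl-5-(prop-1-yn-1-yl)-1-[(triisopropylsilyl)oxy]-2,3,3a,4,5,7a-hexahydro-1H-indene-4-carboxylate (C11 epimers)
Conditions: N-iodosuccinimide (1.1 equiv), MeOH/CH2Cl2 1:4, −20 °C, dark
Reagents that add atoms: N-iodosuccinimide, O=C1CCC(=O)N1I; methanol, CO
Why: Iodonium formation on the most electron-rich, 1,1-disubstituted alkene and Markovnikov opening by methanol at the tertiary carbon (alkoxyiodination) installs the C11 methyl ether and the C12 iodide together.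

Step 14
Reactants: 16 iodomethyl methyl ether, C13-OTIPS
Product: 17 ethyl 1-hydroxy-2-(iodomethyl)-2-methoxy-4-methyl-5-(prop-1-yn-1-yl)-2,3,3a,4,5,7a-hexahydro-1H-indene-4-carboxylate (C11 epimers)
Conditions: HF·pyridine, pyridine, THF, 20 to 40 °C
Reagents that add atoms: none
Why: Fluoride cleaves the Si–O bond under mildly acidic conditions, which avoids an alkoxide next to the primary iodide.

Step 15
Reactants: 17 C13 alcohol
Product: 18 ethyl 2-(iodomethyl)-2-methoxy-4-methyl-1-oxo-5-(prop-1-yn-1-yl)-2,3,3a,4,5,7a-hexahydro-1H-indene-4-carboxylate (C11 epimers)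
Conditions: Dess–Martin periodinane, NaHCO3, CH2Cl2, 0 to 20 °C
Reagents that add atoms: none
Why: Dess–Martin oxidation is base-free, so the β,γ-unsaturated ketone should form without epimerisation at C14 or migration of the C15=C16 alkene.

Step 16
Reactants: 18 2-(iodomethyl)-2-methoxy cyclopentanone (cis-hydrindenone)
Product: 19 ethyl 7-methoxy-1-methyl-5-oxo-2-(prop-1-yn-1-yl)-1,2,4a,5,6,7,8,8a-octahydronaphthalene-1-carboxylate (cis-fused; C11-OMe cis to C8)
Conditions: Bu3SnH (1.3 equiv, syringe pump over 6 h), AIBN (0.2 equiv), benzene (0.005 M), 80 °C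
Reagents that add atoms: none
Why: The tin radical abstracts iodine to give the primary C12 radical, which adds 3-exo-trig to the C13 carbonyl carbon; the cyclopropyloxy radical then breaks the C11–C13 bond, so C12 ends inside the ring and the radical ends at C11, stabilised by the methoxy group. The closest known reaction type is the Dowd–Beckwith ring expansion of 2-(halomethyl)cycloalkanones (radical 1,2-acyl shift), in which an ester usually plays the stabilising role taken here by the α-methoxy group. The only ring closed is the transient cyclopropane (3-exo-trig); the cyclohexanone is not closed but arises from the cyclopentanone by this β-scission. The new stereocentre C11 is set when Bu3SnH delivers hydrogen axially from the convex face of the cis-fused bicycle (C8 equatorial on C9), which leaves the methoxy group equatorial and cis to C8. The step needs rearrangement to beat direct reduction of the C12 radical, which slow stannane addition at high dilution should secure, and scission toward C11 instead of back to C12, which the tertiary α-alkoxy radical secures; 5-exo attack on C15=C16 would build a strained bicyclo[2.2.1]heptanone and should be slower.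

Step 17
Reactants: 19 cis-decalone (C13 ketone)
Product: 20 ethyl 5-hydroxy-7-methoxy-1-methyl-2-(prop-1-yn-1-yl)-1,2,4a,5,6,7,8,8a-octahydronaphthalene-1-carboxylate (C13-OH equatorial, cis to C11-OMe)
Conditions: NaBH4, MeOH, −40 °C
Reagents that add atoms: none
Why: Borohydride attacks the cyclohexanone axially from the convex face (cis to H9 and H14) to give the equatorial C13 alcohol, and the low temperature avoids β-elimination of methanol.

Step 18
Reactants: 20 C13 alcohol
Product: 21 ethyl 7-methoxy-1-methyl-2-(prop-1-yn-1-yl)-5-[(triethylsilyl)oxy]-1,2,4a,5,6,7,8,8a-octahydronaphthalene-1-carboxylate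
Conditions: Et3SiOTf, 2,6-lutidine, CH2Cl2, −78 °C
Reagents that add atoms: triethylsilyl triflate, CC[Si](CC)(CC)OS(=O)(=O)C(F)(F)F
Why: Standard silylation; the TES ether can later be removed in the presence of the C25 TBS ether.

Step 19
Reactants: 21 C13-OTES propynyl ester
Product: 23 ethyl 2-[(E)-2-iodoprop-1-en-1-yl]-7-methoxy-1-methyl-5-[(triethylsilyl)oxy]-1,2,4a,5,6,7,8,8a-octahydronaphthalene-1-carboxylate, via alkenylzirconocene chloride 22 (not isolated)
Conditions: Cp2Zr(H)Cl (2.5 equiv), THF, 20 °C; then I2, THF, −20 °C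
Reagents that add atoms: iodine, II
Why: Hydrozirconation adds syn and, with excess reagent, equilibrates zirconium to the less hindered methyl-bearing carbon (C19); iodinolysis with retention gives the (E)-trisubstituted vinyl iodide, and the hindered neopentyl ester should be tolerated.

Step 20
Reactants: 23 vinyl iodide ester
Product: 24 {2-[(E)-2-iodoprop-1-en-1-yl]-7-methoxy-1-methyl-5-[(triethylsilyl)oxy]-1,2,4a,5,6,7,8,8a-octahydronaphthalen-1-yl}methanol
Conditions: i-Bu2AlH (3 equiv), CH2Cl2, −78 to −20 °C; aq. Rochelle salt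
Reagents that add atoms: none
Why: Hydride reduction of the ester to the primary alcohol leaves the vinyl iodide and the silyl ether untouched.

**Side chain C20–C27 (steps 21–26)**

Step 21
Reactants: 25 tert-butyl [(2R)-1-oxopropan-2-yl]carbamate (N-Boc-D-alaninal)
Product: 26 tert-butyl [(2R,3S,4S)-3-hydroxy-4-methylhex-5-en-2-yl]carbamate
Conditions: diisopropyl (R,R)-tartrate (E)-crotylboronate (1.5 equiv, made by the standard procedure), 4 Å molecular sieves, toluene, −78 °C; aq. NaOH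
Reagents that add atoms: diisopropyl (R,R)-tartrate (E)-crotylboronate, C/C=C/CB1O[C@@H](C(=O)OC(C)C)[C@@H](O1)C(=O)OC(C)C
Why: Tartrate (E)-crotylboration through a chair transition state gives the anti C24/C25 pair, and the (R,R)-reagent attacks the si face of the aldehyde, in line with the Felkin–Anh preference, to set C25 anti to C26.

Step 22
Reactants: 26 tert-butyl [(2R,3S,4S)-3-hydroxy-4-methylhex-5-en-2-yl]carbamate
Product: 28 N-[(2R,3S,4S)-3-hydroxy-4-methylhex-5-en-2-yl]acetamide, via aminium chloride 27 (not isolated)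
Conditions: HCl (4 M in dioxane), 0 to 20 °C; evaporate; then Ac2O (1.1 equiv), Et3N, MeOH, 0 °C
Reagents that add atoms: acetic anhydride, CC(=O)OC(C)=O
Why: Acidolysis of the Boc group and chemoselective N-acetylation in methanol, the amine being far more nucleophilic than the secondary alcohol.

Step 23
Reactants: 28 N-[(2R,3S,4S)-3-hydroxy-4-methylhex-5-en-2-yl]acetamide
Product: 29 N-[(2R,3S,4S)-3-[(tert-butyldimethylsilyl)oxy]-4-methylhex-5-en-2-yl]acetamide
Conditions: t-BuMe2SiOTf, 2,6-lutidine, CH2Cl2, 0 °C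
Reagents that add atoms: tert-butyldimethylsilyl triflate, CC(C)(C)[Si](C)(C)OS(=O)(=O)C(F)(F)F
Why: O-Silylation of the hindered secondary alcohol; any O-silyl imidate of the amide is hydrolysed on work-up.

Step 24
Reactants: 29 N-[(2R,3S,4S)-3-[(tert-butyldimethylsilyl)oxy]-4-methylhex-5-en-2-yl]acetamide
Product: 31 N-[(2R,3S,4R)-3-[(tert-butyldimethylsilyl)oxy]-4-methyl-5-oxopentan-2-yl]acetamide, via ozonide 30 (not isolated)
Conditions: O3, CH2Cl2, −78 °C; then PPh3, −78 to 20 °C; used crude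
Reagents that add atoms: ozone, [O-][O+]=O
Why: Ozonolysis of the only alkene with reductive work-up gives the α-methyl aldehyde, which is used at once to avoid epimerisation at C24.

Step 25
Reactants: 31 N-[(2R,3S,4R)-3-[(tert-butyldimethylsilyl)oxy]-4-methyl-5-oxopentan-2-yl]acetamide
Product: 32 N-[(2R,3S,4S,5R,6R)-3-[(tert-butyldimethylsilyl)oxy]-5-hydroxy-4,6-dimethyloct-7-en-2-yl]acetamide
Conditions: diisopropyl (S,S)-tartrate (E)-crotylboronate (1.5 equiv), 4 Å molecular sieves, toluene, −78 °C; aq. NaOH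
Reagents that add atoms: diisopropyl (S,S)-tartrate (E)-crotylboronate, C/C=C/CB1O[C@H](C(=O)OC(C)C)[C@H](O1)C(=O)OC(C)C
Why: (E)-Crotylboration gives the anti C22/C23 pair, and the (S,S)-reagent attacks the re face, which is also the Felkin face of the α-methyl aldehyde (matched pair), giving C23 syn to C24.

Step 26
Reactants: 32 N-[(2R,3S,4S,5R,6R)-3-[(tert-butyldimethylsilyl)oxy]-5-hydroxy-4,6-dimethyloct-7-en-2-yl]acetamide
Product: 33 N-[(2R,3S,4S,5R,6R,7E)-3-[(tert-butyldimethylsilyl)oxy]-5-hydroxy-4,6-dimethyl-8-(4,4,5,5-tetramethyl-1,3,2-dioxaborolan-2-yl)oct-7-en-2-yl]acetamide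
Conditions: vinylboronic acid pinacol ester (3 equiv), second-generation Grubbs catalyst (H2IMes)(PCy3)Cl2Ru=CHPh (5 mol %), CH2Cl2, 40 °C
Reagents that add atoms: vinylboronic acid pinacol ester, C=CB1OC(C)(C)C(C)(C)O1
Why: Olefin cross-metathesis gives the (E)-alkenyl boronate under thermodynamic control, and the allylic methyl branch suppresses homodimerisation.

**Acid C1–C5 (steps 27–29)**

Step 27
Reactants: 34 but-2-yn-1-ol
Product: 36 (Z)-3-iodobut-2-en-1-ol, via sodium alkenylalanate 35 (not isolated)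
Conditions: NaAlH2(OCH2CH2OMe)2 (1.5 equiv), THF, 0 to 20 °C; then I2, THF, −78 to 0 °C
Reagents that add atoms: iodine, II
Why: Hydroxyl-directed trans-hydroalumination places aluminium on C3 in a five-membered alanate, cis to the CH2O group, and iodinolysis with retention gives the (Z)-vinyl iodide.

Step 28
Reactants: 36 (Z)-3-iodobut-2-en-1-ol
Product: 38 ethyl (2E,4Z)-5-iodohexa-2,4-dienoate, via (Z)-3-iodobut-2-enal 37 (not isolated)
Conditions: MnO2 (15 equiv), Ph3P=CHCO2Et (1.3 equiv), CH2Cl2, 20 °C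
Reagents that add atoms: ethyl (triphenylphosphoranylidene)acetate, CCOC(=O)C=P(c1ccccc1)(c1ccccc1)c1ccccc1
Why: Tandem allylic oxidation–Wittig reaction traps the sensitive (Z)-enal in situ, and the stabilised ylide gives the (E)-enoate without touching the Z-vinyl iodide.

Step 29
Reactants: 38 ethyl (2E,4Z)-5-iodohexa-2,4-dienoate
Product: 39 (2E,4Z)-5-iodohexa-2,4-dienoic acid
Conditions: LiOH, THF/H2O 3:1, 0 to 20 °C; then aq. HCl to pH 3
Reagents that add atoms: lithium hydroxide, [Li+].[OH-]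
Why: Mild saponification of the ethyl ester leaves both alkene geometries intact.

**Assembly (steps 30–37)**

Step 30
Reactants: 24 core vinyl iodide alcohol; 33 C20–C27 alkenyl boronate
Product: 40 C7–C27 seco-diol: (18E,20E)-diene, C7H2OH and C23-OH free, C13-OTES, C25-OTBS, C26-NHAc
Conditions: Pd(PPh3)4 (10 mol %), TlOEt (2 equiv), THF/H2O 3:1, 20 °C
Reagents that add atoms: none
Why: Suzuki–Miyaura coupling proceeds with retention at both alkenes to give the (18E,20E)-diene, and TlOEt speeds transmetalation so that it runs at room temperature with free hydroxyl and amide groups.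

Step 31
Reactants: 40 seco-diol
Product: 41 C7 aldehyde (C23-OH free)
Conditions: TEMPO (0.2 equiv), PhI(OAc)2 (1.3 equiv), CH2Cl2, 20 °C
Reagents that add atoms: none
Why: Oxoammonium (TEMPO) oxidation selects the primary over the hindered secondary alcohol.

Step 32
Reactants: 41 C7 aldehyde
Product: 42 (6E)-alkenyl pinacol boronate at C6 (C23-OH free)
Conditions: Cl2CHB(pin), CrCl2 (8 equiv), LiI (4 equiv), THF, 20 °C
Reagents that add atoms: 2-(dichloromethyl)-4,4,5,5-tetramethyl-1,3,2-dioxaborolane, ClC(Cl)B1OC(C)(C)C(C)(C)O1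
Why: Takai–Utimoto-type boryl olefination (geminal dichromium reagent) converts the non-enolisable aldehyde into the (E)-alkenyl boronate and tolerates free OH and NH groups.

Step 33
Reactants: 42 alkenyl boronate alcohol; 39 (2E,4Z)-5-iodohexa-2,4-dienoic acid
Product: 44 C23 ester of 42 with 39 (seco vinyl iodide/alkenyl boronate), via mixed anhydride 43 (not isolated)
Conditions: 39 (1.5 equiv), 2,4,6-trichlorobenzoyl chloride, Et3N, THF, 20 °C; then 42, DMAP, toluene, 20 °C
Reagents that add atoms: none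
Why: Yamaguchi esterification through the mixed anhydride acylates the hindered C23 alcohol, the only free hydroxyl group.

Step 34
Reactants: 44 seco ester
Product: 45 13-O-decarbamoyl-13-O-(triethylsilyl)-25-O-(tert-butyldimethylsilyl)superstolide A
Conditions: Pd(PPh3)4 (20 mol %), TlOEt (3 equiv), THF/H2O 4:1 (0.001 M), 20 °C
Reagents that add atoms: none
Why: Intramolecular Suzuki–Miyaura coupling under high dilution closes the 16-membered ring at C5–C6 between two sp2 carbons with retention of the 4Z and 6E geometries.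

Step 35
Reactants: 45 bis-silyl macrolide
Product: 46 13-O-decarbamoyl-25-O-(tert-butyldimethylsilyl)superstolide A
Conditions: HF·pyridine, pyridine, THF, 0 °C
Reagents that add atoms: none
Why: Buffered fluoride removes the secondary TES ether much faster than the hindered TBS ether.

Step 36
Reactants: 46 C13 alcohol
Product: 48 25-O-(tert-butyldimethylsilyl)superstolide A, via N-trichloroacetyl carbamate 47 (not isolated)
Conditions: Cl3CC(O)NCO (1.5 equiv), CH2Cl2, 0 °C; then neutral Al2O3, 20 °C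
Reagents that add atoms: trichloroacetyl isocyanate, O=C=NC(=O)C(Cl)(Cl)Cl
Why: The alcohol adds to the highly electrophilic isocyanate and the trichloroacetyl group is then hydrolysed on neutral alumina, giving the primary carbamate without a base that could open the lactone.

Step 37
Reactants: 48 25-O-(tert-butyldimethylsilyl)superstolide A
Product: 49 superstolide A
Conditions: HF·pyridine, THF, 20 °C
Reagents that add atoms: none
Why: Fluoride removes the last silyl ether under mildly acidic conditions that the polyene lactone and the carbamate should tolerate.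

**Compound list**
1 | (E)-1,2-dichloroethene | Cl/C=C/Cl | starting material
2 | (E)-1-chloropent-1-en-3-yne | CC#C/C=C/Cl | intermediate
3 | trimethyl[(E)-hept-3-ene-1,5-diyn-1-yl]silane | CC#C/C=C/C#C[Si](C)(C)C | intermediate
4 | 4-[(tert-butyldimethylsilyl)oxy]butanal | O=CCCCO[Si](C)(C)C(C)(C)C | starting material
5 | 4-[(tert-butyldimethylsilyl)oxy]-2-methylidenebutanal | C=C(C=O)CCO[Si](C)(C)C(C)(C)C | intermediate
6 | lithium (E)-hept-3-ene-1,5-diyn-1-ide | [Li]C#C/C=C/C#CC | intermediate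
7 | rac-(E)-1-[(tert-butyldimethylsilyl)oxy]-3-methylideneundec-7-ene-5,9-diyn-4-ol | C=C(CCO[Si](C)(C)C(C)(C)C)C(O)C#C/C=C/C#CC | intermediate
8 | (E)-1-[(tert-butyldimethylsilyl)oxy]-3-methylideneundec-7-ene-5,9-diyn-4-one | C=C(CCO[Si](C)(C)C(C)(C)C)C(=O)C#C/C=C/C#CC | intermediate
9 | (4R,7E)-1-[(tert-butyldimethylsilyl)oxy]-3-methylideneundec-7-ene-5,9-diyn-4-ol | C=C(CCO[Si](C)(C)C(C)(C)C)[C@@H](O)C#C/C=C/C#CC | intermediate
10 | (4S,5E,7E)-1-[(tert-butyldimethylsilyl)oxy]-3-methylideneundeca-5,7-dien-9-yn-4-ol | C=C(CCO[Si](C)(C)C(C)(C)C)[C@@H](O)/C=C/C=C/C#CC | intermediate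
11 | (4S,5E,7E)-1-[(tert-butyldimethylsilyl)oxy]-3-methylidene-4-[(triisopropylsilyl)oxy]undeca-5,7-dien-9-yne | C=C(CCO[Si](C)(C)C(C)(C)C)[C@@H](O[Si](C(C)C)(C(C)C)C(C)C)/C=C/C=C/C#CC | intermediate
12 | (4S,5E,7E)-3-methylidene-4-[(triisopropylsilyl)oxy]undeca-5,7-dien-9-yn-1-ol | C=C(CCO)[C@@H](O[Si](C(C)C)(C(C)C)C(C)C)/C=C/C=C/C#CC | intermediate
13 | (4S,5E,7E)-3-methylidene-4-[(triisopropylsilyl)oxy]undeca-5,7-dien-9-ynal | C=C(CC=O)[C@@H](O[Si](C(C)C)(C(C)C)C(C)C)/C=C/C=C/C#CC | intermediate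
14 | ethyl (2Z,6S,7E,9E)-2-methyl-5-methylidene-6-[(triisopropylsilyl)oxy]trideca-2,7,9-trien-11-ynoate | CCOC(=O)/C(C)=C\CC(=C)[C@@H](O[Si](C(C)C)(C(C)C)C(C)C)/C=C/C=C/C#CC | intermediate
15 | ethyl 4-methyl-2-methylidene-5-(prop-1-yn-1-yl)-1-[(triisopropylsilyl)oxy]-2,3,3a,4,5,7a-hexahydro-1H-indene-4-carboxylate (cis-fused; OTIPS cis to H14) | C=C1[C@@H](O[Si](C(C)C)(C(C)C)C(C)C)[C@@H]2C=C[C@H](C#CC)[C@@](C(=O)OCC)(C)[C@@H]2C1 | intermediate
16 | ethyl 2-(iodomethyl)-2-methoxy-4-methyl-5-(prop-1-yn-1-yl)-1-[(triisopropylsilyl)oxy]-2,3,3a,4,5,7a-hexahydro-1H-indene-4-carboxylate (C11 epimers) | COC1(CI)[C@@H](O[Si](C(C)C)(C(C)C)C(C)C)[C@@H]2C=C[C@H](C#CC)[C@@](C(=O)OCC)(C)[C@@H]2C1 | intermediate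
17 | ethyl 1-hydroxy-2-(iodomethyl)-2-methoxy-4-methyl-5-(prop-1-yn-1-yl)-2,3,3a,4,5,7a-hexahydro-1H-indene-4-carboxylate (C11 epimers) | COC1(CI)[C@@H](O)[C@@H]2C=C[C@H](C#CC)[C@@](C(=O)OCC)(C)[C@@H]2C1 | intermediate
18 | ethyl 2-(iodomethyl)-2-methoxy-4-methyl-1-oxo-5-(prop-1-yn-1-yl)-2,3,3a,4,5,7a-hexahydro-1H-indene-4-carboxylate (C11 epimers) | COC1(CI)C(=O)[C@@H]2C=C[C@H](C#CC)[C@@](C(=O)OCC)(C)[C@@H]2C1 | intermediate
19 | ethyl 7-methoxy-1-methyl-5-oxo-2-(prop-1-yn-1-yl)-1,2,4a,5,6,7,8,8a-octahydronaphthalene-1-carboxylate (cis-fused) | CO[C@@H]1CC(=O)[C@@H]2C=C[C@H](C#CC)[C@@](C(=O)OCC)(C)[C@@H]2C1 | intermediate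
20 | ethyl 5-hydroxy-7-methoxy-1-methyl-2-(prop-1-yn-1-yl)-1,2,4a,5,6,7,8,8a-octahydronaphthalene-1-carboxylate | CO[C@@H]1C[C@H](O)[C@@H]2C=C[C@H](C#CC)[C@@](C(=O)OCC)(C)[C@@H]2C1 | intermediate
21 | ethyl 7-methoxy-1-methyl-2-(prop-1-yn-1-yl)-5-[(triethylsilyl)oxy]-1,2,4a,5,6,7,8,8a-octahydronaphthalene-1-carboxylate | CO[C@@H]1C[C@H](O[Si](CC)(CC)CC)[C@@H]2C=C[C@H](C#CC)[C@@](C(=O)OCC)(C)[C@@H]2C1 | intermediate
22 | (E)-alkenylzirconocene chloride of 21 (Zr on C19) | CO[C@@H]1C[C@H](O[Si](CC)(CC)CC)[C@@H]2C=C[C@H](/C=C(C)/[Zr](Cl)(C3C=CC=C3)C3C=CC=C3)[C@@](C(=O)OCC)(C)[C@@H]2C1 | intermediate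
23 | ethyl 2-[(E)-2-iodoprop-1-en-1-yl]-7-methoxy-1-methyl-5-[(triethylsilyl)oxy]-1,2,4a,5,6,7,8,8a-octahydronaphthalene-1-carboxylate | CO[C@@H]1C[C@H](O[Si](CC)(CC)CC)[C@@H]2C=C[C@H](/C=C(C)/I)[C@@](C(=O)OCC)(C)[C@@H]2C1 | intermediate
24 | {2-[(E)-2-iodoprop-1-en-1-yl]-7-methoxy-1-methyl-5-[(triethylsilyl)oxy]-1,2,4a,5,6,7,8,8a-octahydronaphthalen-1-yl}methanol | CO[C@@H]1C[C@H](O[Si](CC)(CC)CC)[C@@H]2C=C[C@H](/C=C(C)/I)[C@@](CO)(C)[C@@H]2C1 | intermediate
25 | tert-butyl [(2R)-1-oxopropan-2-yl]carbamate | C[C@@H](NC(=O)OC(C)(C)C)C=O | starting material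
26 | tert-butyl [(2R,3S,4S)-3-hydroxy-4-methylhex-5-en-2-yl]carbamate | C=C[C@H](C)[C@H](O)[C@@H](C)NC(=O)OC(C)(C)C | intermediate
27 | (2R,3S,4S)-3-hydroxy-4-methylhex-5-en-2-aminium chloride | C=C[C@H](C)[C@H](O)[C@@H](C)[NH3+].[Cl-] | intermediate
28 | N-[(2R,3S,4S)-3-hydroxy-4-methylhex-5-en-2-yl]acetamide | C=C[C@H](C)[C@H](O)[C@@H](C)NC(C)=O | intermediate
29 | N-[(2R,3S,4S)-3-[(tert-butyldimethylsilyl)oxy]-4-methylhex-5-en-2-yl]acetamide | C=C[C@H](C)[C@H](O[Si](C)(C)C(C)(C)C)[C@@H](C)NC(C)=O | intermediate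
30 | 1,2,4-trioxolane (ozonide) of 29 | O1COOC1[C@H](C)[C@H](O[Si](C)(C)C(C)(C)C)[C@@H](C)NC(C)=O | intermediate
31 | N-[(2R,3S,4R)-3-[(tert-butyldimethylsilyl)oxy]-4-methyl-5-oxopentan-2-yl]acetamide | O=C[C@H](C)[C@H](O[Si](C)(C)C(C)(C)C)[C@@H](C)NC(C)=O | intermediate
32 | N-[(2R,3S,4S,5R,6R)-3-[(tert-butyldimethylsilyl)oxy]-5-hydroxy-4,6-dimethyloct-7-en-2-yl]acetamide | C=C[C@@H](C)[C@@H](O)[C@H](C)[C@H](O[Si](C)(C)C(C)(C)C)[C@@H](C)NC(C)=O | intermediate
33 | N-[(2R,3S,4S,5R,6R,7E)-3-[(tert-butyldimethylsilyl)oxy]-5-hydroxy-4,6-dimethyl-8-(4,4,5,5-tetramethyl-1,3,2-dioxaborolan-2-yl)oct-7-en-2-yl]acetamide | CC1(C)OB(OC1(C)C)/C=C/[C@@H](C)[C@@H](O)[C@H](C)[C@H](O[Si](C)(C)C(C)(C)C)[C@@H](C)NC(C)=O | intermediate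
34 | but-2-yn-1-ol | CC#CCO | starting material
35 | sodium 2,2-bis(2-methoxyethoxy)-3-methyl-2,5-dihydro-1,2-oxaaluminol-2-uide (alkenylalanate) | [Na+].CC1=CCO[Al-]1(OCCOC)OCCOC | intermediate
36 | (Z)-3-iodobut-2-en-1-ol | OC/C=C(C)\I | intermediate
37 | (Z)-3-iodobut-2-enal | O=C/C=C(C)\I | intermediate
38 | ethyl (2E,4Z)-5-iodohexa-2,4-dienoate | CCOC(=O)/C=C/C=C(C)\I | intermediate
39 | (2E,4Z)-5-iodohexa-2,4-dienoic acid | OC(=O)/C=C/C=C(C)\I | intermediate
40 | C7–C27 seco-diol (C7H2OH, C23-OH free; C13-OTES; C25-OTBS; 18E,20E) | CO[C@@H]1C[C@H](O[Si](CC)(CC)CC)[C@@H]2C=C[C@H](/C=C(C)/C=C/[C@@H](C)[C@@H](O)[C@H](C)[C@H](O[Si](C)(C)C(C)(C)C)[C@@H](C)NC(C)=O)[C@@](CO)(C)[C@@H]2C1 | intermediate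
41 | C7 aldehyde of 40 | CO[C@@H]1C[C@H](O[Si](CC)(CC)CC)[C@@H]2C=C[C@H](/C=C(C)/C=C/[C@@H](C)[C@@H](O)[C@H](C)[C@H](O[Si](C)(C)C(C)(C)C)[C@@H](C)NC(C)=O)[C@@](C=O)(C)[C@@H]2C1 | intermediate
42 | (6E)-alkenyl pinacol boronate (C6–B) with free C23-OH | CO[C@@H]1C[C@H](O[Si](CC)(CC)CC)[C@@H]2C=C[C@H](/C=C(C)/C=C/[C@@H](C)[C@@H](O)[C@H](C)[C@H](O[Si](C)(C)C(C)(C)C)[C@@H](C)NC(C)=O)[C@@](/C=C/B3OC(C)(C)C(C)(C)O3)(C)[C@@H]2C1 | intermediate
43 | (2E,4Z)-5-iodohexa-2,4-dienoic 2,4,6-trichlorobenzoic anhydride | O=C(OC(=O)/C=C/C=C(C)\I)c1c(Cl)cc(Cl)cc1Cl | intermediate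
44 | C23 (2E,4Z)-5-iodohexa-2,4-dienoate of 42 | CO[C@@H]1C[C@H](O[Si](CC)(CC)CC)[C@@H]2C=C[C@H](/C=C(C)/C=C/[C@@H](C)[C@@H](OC(=O)/C=C/C=C(C)\I)[C@H](C)[C@H](O[Si](C)(C)C(C)(C)C)[C@@H](C)NC(C)=O)[C@@](/C=C/B3OC(C)(C)C(C)(C)O3)(C)[C@@H]2C1 | intermediate
45 | 13-O-decarbamoyl-13-O-(triethylsilyl)-25-O-(tert-butyldimethylsilyl)superstolide A | CO[C@@H]1C[C@H](O[Si](CC)(CC)CC)[C@@H]2C=C[C@@H]3/C=C(C)/C=C/[C@@H](C)[C@H]([C@H](C)[C@H](O[Si](C)(C)C(C)(C)C)[C@@H](C)NC(C)=O)OC(=O)/C=C/C=C(C)\C=C\[C@]3(C)[C@@H]2C1 | intermediate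
46 | 13-O-decarbamoyl-25-O-(tert-butyldimethylsilyl)superstolide A | CO[C@@H]1C[C@H](O)[C@@H]2C=C[C@@H]3/C=C(C)/C=C/[C@@H](C)[C@H]([C@H](C)[C@H](O[Si](C)(C)C(C)(C)C)[C@@H](C)NC(C)=O)OC(=O)/C=C/C=C(C)\C=C\[C@]3(C)[C@@H]2C1 | intermediate
47 | N-(trichloroacetyl)-25-O-(tert-butyldimethylsilyl)superstolide A | CO[C@@H]1C[C@H](OC(=O)NC(=O)C(Cl)(Cl)Cl)[C@@H]2C=C[C@@H]3/C=C(C)/C=C/[C@@H](C)[C@H]([C@H](C)[C@H](O[Si](C)(C)C(C)(C)C)[C@@H](C)NC(C)=O)OC(=O)/C=C/C=C(C)\C=C\[C@]3(C)[C@@H]2C1 | intermediate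
48 | 25-O-(tert-butyldimethylsilyl)superstolide A | CO[C@@H]1C[C@H](OC(N)=O)[C@@H]2C=C[C@@H]3/C=C(C)/C=C/[C@@H](C)[C@H]([C@H](C)[C@H](O[Si](C)(C)C(C)(C)C)[C@@H](C)NC(C)=O)OC(=O)/C=C/C=C(C)\C=C\[C@]3(C)[C@@H]2C1 | intermediate
49 | superstolide A | CO[C@@H]1C[C@H](OC(N)=O)[C@@H]2C=C[C@@H]3/C=C(C)/C=C/[C@@H](C)[C@H]([C@H](C)[C@H](O)[C@@H](C)NC(C)=O)OC(=O)/C=C/C=C(C)\C=C\[C@]3(C)[C@@H]2C1 | target

**Step count**
Total: 37 steps. Longest linear sequence: 27 steps (steps 1, 2, 4–20, 30–37, from (E)-1,2-dichloroethene).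

**Steps most likely to fail**

Step 16. The stannane may transfer hydrogen to the C12 radical before the acyl shift, or the 3-exo addition to the hindered ketone may be slow. Fallback: an ionic ring closure replaces the radical chain. From 18, SmI2 in THF at −78 °C (Barbier-type closure of the alkylsamarium onto the ketone) should give the isolable cyclopropanol F1, a 1-hydroxy-5-methoxybicyclo[3.1.0]hexane fused to the cyclohexene. One-electron oxidation of F1 with manganese tris(picolinate), Mn(pic)3, in DMF in the presence of Bu3SnH should open the alkoxy radical at the ring-fusion bond and reduce the C11 radical, returning to the route at 19.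

Step 12. Facial selectivity may be poor, because a single allylic silyloxy centre has to decide the diene face. Fallback: a temporary lactone fixes the face instead of sterics. From 10, Mitsunobu esterification (PPh3, diisopropyl azodicarboxylate) with 2-[bis(2,2,2-trifluoroethoxy)phosphoryl]propanoic acid inverts C13 and gives phosphonate ester F2. Removal of the TBS group (pyridinium p-toluenesulfonate, MeOH) gives alcohol F3, and Dess–Martin oxidation gives aldehyde F4. Intramolecular Still–Gennari olefination (K2CO3, 18-crown-6, toluene, high dilution) closes the seven-membered (Z)-enoate lactone F5. On heating, the diene on C13 can reach only one face of the ring dienophile, which should give the tricyclic lactone F6 with C8, C9, C14 and C17 as in the target. Ethanolysis (K2CO3, EtOH) gives hydroxy ester F7, iodomethoxylation as in step 13 gives F8, and Dess–Martin oxidation of F8 returns to the route at 18.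

Step 32. Addition of the bulky geminal dichromium reagent to the neopentyl aldehyde may be slow, with competing reduction of the aldehyde. Fallback: alkyne homologation and hydroboration replace the chromium olefination. From 41, dimethyl (1-diazo-2-oxopropyl)phosphonate with K2CO3 in MeOH should give the terminal alkyne F9 (C8 is quaternary, so nothing can epimerise). Hydroboration with pinacolborane catalysed by Cp2Zr(H)Cl (syn addition, boron on the terminal carbon) returns to the route at 42.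

Further compounds
F1 | step 16 | cyclopropanol from 18 (C13(OH)–C12–C11(OMe) three-membered ring fused to the cyclopentane) | COC12CC1(O)[C@@H]3C=C[C@H](C#CC)[C@@](C(=O)OCC)(C)[C@@H]3C2
F2 | step 12 | (4R,5E,7E)-1-[(tert-butyldimethylsilyl)oxy]-3-methylideneundeca-5,7-dien-9-yn-4-yl 2-[bis(2,2,2-trifluoroethoxy)phosphoryl]propanoate | C=C(CCO[Si](C)(C)C(C)(C)C)[C@H](OC(=O)C(C)P(=O)(OCC(F)(F)F)OCC(F)(F)F)/C=C/C=C/C#CC
F3 | step 12 | (4R,5E,7E)-1-hydroxy-3-methylideneundeca-5,7-dien-9-yn-4-yl 2-[bis(2,2,2-trifluoroethoxy)phosphoryl]propanoate | C=C(CCO)[C@H](OC(=O)C(C)P(=O)(OCC(F)(F)F)OCC(F)(F)F)/C=C/C=C/C#CC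
F4 | step 12 | (4R,5E,7E)-3-methylidene-1-oxoundeca-5,7-dien-9-yn-4-yl 2-[bis(2,2,2-trifluoroethoxy)phosphoryl]propanoate | C=C(CC=O)[C@H](OC(=O)C(C)P(=O)(OCC(F)(F)F)OCC(F)(F)F)/C=C/C=C/C#CC
F5 | step 12 | (7R)-7-[(1E,3E)-hepta-1,3-dien-5-yn-1-yl]-3-methyl-6-methylidene-6,7-dihydro-5H-oxepin-2-one | C=C1C/C=C(C)\C(=O)O[C@@H]1/C=C/C=C/C#CC
F6 | step 12 | tricyclic lactone: Diels–Alder adduct of F5 with C13–O–C7(=O) bridge | C=C1[C@H](O3)[C@@H]2C=C[C@H](C#CC)[C@@](C3=O)(C)[C@@H]2C1
F7 | step 12 | ethyl 1-hydroxy-4-methyl-2-methylidene-5-(prop-1-yn-1-yl)-2,3,3a,4,5,7a-hexahydro-1H-indene-4-carboxylate (C13-OH cis to C8) | C=C1[C@H](O)[C@@H]2C=C[C@H](C#CC)[C@@](C(=O)OCC)(C)[C@@H]2C1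
F8 | step 12 | C13 epimer of 17 | COC1(CI)[C@H](O)[C@@H]2C=C[C@H](C#CC)[C@@](C(=O)OCC)(C)[C@@H]2C1
F9 | step 32 | terminal alkyne (C7≡C6) from aldehyde 41 | CO[C@@H]1C[C@H](O[Si](CC)(CC)CC)[C@@H]2C=C[C@H](/C=C(C)/C=C/[C@@H](C)[C@@H](O)[C@H](C)[C@H](O[Si](C)(C)C(C)(C)C)[C@@H](C)NC(C)=O)[C@@](C#C)(C)[C@@H]2C1
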